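The dihydropyranone is disconnected at C3=C4 and at O1–C6, a C–O bond that is allylic to the exocyclic C1'=C2' E-olefin. The precursor therefore carries its acrylate not on C6 but on C2', at the far end of the transposed allyl system C6=C1'–C2', with a skipped terminal vinyl group at C4. In one operation a divalent palladium catalyst shuttles the acrylate suprafacially from C2' to C6 while a ruthenium carbene closes the ring by metathesis, which drains the ester equilibrium and relays C2' chirality to C6. All other stereocentres descend from a purchased syn-diol acetonide through 1,3-anti aldol and Evans–Tishchenko steps.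

Key step: step 9

Remark: ring atoms are numbered O1, C2 (carbonyl) to C6 and side-chain carbons C1' to C10' outward from C6; 1 is taken as the commercially available statin side-chain aldehyde.

Step 1
Reactants: 1 tert-butyl 2-[(4R,6S)-6-formyl-2,2-dimethyl-1,3-dioxan-4-yl]acetate; 2 benzyltriphenylphosphonium bromide
Product: 4 tert-butyl 2-[(4R,6S)-2,2-dimethyl-6-(2-phenylethenyl)-1,3-dioxan-4-yl]acetate (E/Z mixture), via benzylidenetriphenylphosphorane 3 (not isolated)
Conditions: 2, NaN(SiMe3)2, THF, 0 °C; then 1, −78 °C to rt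
Reagents that add atoms: none
Why: Wittig olefination of the α-alkoxy aldehyde with the semi-stabilised ylide should proceed at low temperature without epimerisation of the diequatorial acetonide, creates no stereocentre, and gives an E/Z mixture that is immaterial because step 2 saturates the olefin.

Step 2
Reactants: 4 tert-butyl 2-[(4R,6S)-2,2-dimethyl-6-(2-phenylethenyl)-1,3-dioxan-4-yl]acetate
Product: 5 tert-butyl 2-[(4R,6R)-2,2-dimethyl-6-(2-phenylethyl)-1,3-dioxan-4-yl]acetate
Conditions: H2 (1 atm), Pd/C, EtOAc, rt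
Reagents that add atoms: none
Why: Heterogeneous catalytic hydrogenation saturates the styrene while ester, acetonide and arene are inert, and the configuration at C6 of the dioxane is untouched (its descriptor changes by priority only).

Step 3
Reactants: 5 tert-butyl 2-[(4R,6R)-2,2-dimethyl-6-(2-phenylethyl)-1,3-dioxan-4-yl]acetate
Product: 6 2-[(4R,6R)-2,2-dimethyl-6-(2-phenylethyl)-1,3-dioxan-4-yl]acetaldehyde
Conditions: iBu2AlH (1.1 equiv), CH2Cl2, −78 °C; MeOH, then aq. potassium sodium tartrate
Reagents that add atoms: none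
Why: Partial reduction of the ester with iBu2AlH should stop at the chelated tetrahedral aluminium hemiacetal at −78 °C, which releases the aldehyde only on work-up.

Step 4
Reactants: 7 pent-1-en-4-yne
Product: 9 (3E)-hepta-3,6-dien-2-one, via alkenylzirconocene chloride 8 (not isolated)
Conditions: Cp2Zr(H)Cl (1.0 equiv), CH2Cl2, rt; then AcCl, CuBr·SMe2 (10 mol%), THF, 0 °C to rt
Reagents that add atoms: acetyl chloride, CC(=O)Cl
Why: Hydrozirconation adds Zr–H syn and anti-Markovnikov, far faster to the terminal alkyne than to the monosubstituted olefin, and the (E)-alkenylzirconocene is acylated with retention of geometry through copper-mediated acyl transfer (hydrozirconation/acylation).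

Step 5
Reactants: 9 (3E)-hepta-3,6-dien-2-one
Product: 11 trimethyl{[(3E)-hepta-1,3,6-trien-2-yl]oxy}silane, via lithium enolate 10 (not isolated)
Conditions: Me3SiCl (2 equiv), then LiN(iPr)2 (1.1 equiv), THF, −78 °C (internal quench)
Reagents that add atoms: chlorotrimethylsilane, C[Si](C)(C)Cl
Why: Kinetic enolisation of the enone with the hindered amide removes an α'-methyl proton to give the cross-conjugated enolate, which the silyl chloride already present traps on oxygen before it can equilibrate to the extended dienolate (internal-quench silyl enol ether formation).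

Step 6
Reactants: 6 2-[(4R,6R)-2,2-dimethyl-6-(2-phenylethyl)-1,3-dioxan-4-yl]acetaldehyde; 11 trimethyl{[(3E)-hepta-1,3,6-trien-2-yl]oxy}silane
Product: 12 (4E,8S)-8-hydroxy-9-[(4S,6R)-2,2-dimethyl-6-(2-phenylethyl)-1,3-dioxan-4-yl]nona-1,4-dien-6-one
Conditions: BF3·OEt2 (1.1 equiv), CH2Cl2, −78 °C; aq. NaHCO3 at −78 °C
Reagents that add atoms: none
Why: Mukaiyama aldol addition through an open transition state: the BF3-bound β-alkoxy aldehyde reacts in the conformation that opposes the C=O and C6'–O dipoles, so the enol silane attacks the face that gives the 1,3-anti C4' carbinol by substrate control.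

Step 7
Reactants: 12 (4E,8S)-8-hydroxy-9-[(4S,6R)-2,2-dimethyl-6-(2-phenylethyl)-1,3-dioxan-4-yl]nona-1,4-dien-6-one
Product: 13 (2R,4R,5E)-1-[(4R,6R)-2,2-dimethyl-6-(2-phenylethyl)-1,3-dioxan-4-yl]-4-hydroxynona-5,8-dien-2-yl acetate
Conditions: MeCHO (8 equiv), SmI2 (0.3 equiv, premixed with the MeCHO), THF, −10 °C
Reagents that add atoms: acetaldehyde, CC=O
Why: Evans–Tishchenko reduction: the samarium-bound hemiacetal formed from the C4' hydroxyl and acetaldehyde delivers hydride intramolecularly through a six-membered chair to the C2' ketone, which sets the 1,3-anti (R)-C2' carbinol and leaves the acetate on O4' in the same event.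

Step 8
Reactants: 13 (2R,4R,5E)-1-[(4R,6R)-2,2-dimethyl-6-(2-phenylethyl)-1,3-dioxan-4-yl]-4-hydroxynona-5,8-dien-2-yl acetate
Product: 14 (2S,4R,5E)-2-(acetyloxy)-1-[(4R,6R)-2,2-dimethyl-6-(2-phenylethyl)-1,3-dioxan-4-yl]nona-5,8-dien-4-yl prop-2-enoate
Conditions: acryloyl chloride (1.5 equiv), iPr2NEt, DMAP (5 mol%), CH2Cl2, −40 to −20 °C
Reagents that add atoms: acryloyl chloride, C=CC(=O)Cl
Why: Amine-mediated O-acylation of the secondary allylic alcohol with the acid chloride is fast at low temperature, where 1,3-acetyl migration is slow, and it touches no stereocentre (the C2 descriptor changes by priority only).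

Step 9
Reactants: 14 (2S,4R,5E)-2-(acetyloxy)-1-[(4R,6R)-2,2-dimethyl-6-(2-phenylethyl)-1,3-dioxan-4-yl]nona-5,8-dien-4-yl prop-2-enoate
Product: 16 (2R,4E)-1-[(4R,6R)-2,2-dimethyl-6-(2-phenylethyl)-1,3-dioxan-4-yl]-5-[(2S)-6-oxo-3,6-dihydro-2H-pyran-2-yl]pent-4-en-2-yl acetate, via transposed acrylate 15 (not isolated)
Conditions: PdCl2(MeCN)2 (10 mol%), second-generation Hoveyda–Grubbs catalyst [RuCl2(H2IMes)(=CH-C6H4-2-OiPr)] (10 mol%), 1,4-benzoquinone (20 mol%), CH2Cl2 (3 mM), 40 °C
Reagents that add atoms: none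
Why: PdCl2(MeCN)2 activates the C6=C1' olefin of 14, the acrylate carbonyl oxygen adds to C6 anti to palladium to give a 1,3-dioxan-2-ylium alkylpalladium intermediate, and anti-deoxypalladation at C2'–O completes a net suprafacial [3,3] acyloxy shift that equilibrates 14 with 15; the ruthenium alkylidene then loads on the terminal vinyl group and ring-closing metathesis onto the acrylate of 15 forms C3=C4 with loss of ethylene. The closest known reaction types are the PdCl2(MeCN)2-catalysed 1,3-transposition of allylic acetates and the one-pot Overman rearrangement/ring-closing metathesis sequence, so the concurrent use of the two catalysts is the untested element. The O1–C6 bond forms in the 6-endo closure of the transient dioxanylium ring, and the lactone ring itself closes by six-membered ring-closing metathesis, which enforces the Z geometry of C3=C4. C6 is controlled by 1,3-chirality transfer from C2': in the chair-like arrangement the C3' chain is pseudo-equatorial, so the (R)-C2', E-olefin substrate delivers oxygen to the same face of the allyl system and should give (S)-C6 together with the E C1'=C2' olefin. The step needs selection between the two equilibrating esters, and ring size secures it, because 15 closes a six-membered ring whereas 14 could only form an eight-membered ring across an E-olefin or a butenolide through its internal olefin, so the irreversible metathesis drains the mixture through 15.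

Step 10
Reactants: 16 (2R,4E)-1-[(4R,6R)-2,2-dimethyl-6-(2-phenylethyl)-1,3-dioxan-4-yl]-5-[(2S)-6-oxo-3,6-dihydro-2H-pyran-2-yl]pent-4-en-2-yl acetate
Product: 17 (1E,4R,6R,8R)-6,8-dihydroxy-1-[(2S)-6-oxo-3,6-dihydro-2H-pyran-2-yl]-10-phenyldec-1-en-4-yl acetate
Conditions: AcOH/H2O (4:1), 45 °C
Reagents that add atoms: none
Why: Acid-catalysed hydrolysis of the isopropylidene acetal frees the syn-1,3-diol, while the acetate, the lactone and the olefins tolerate aqueous acetic acid and no stereocentre is involved.

Compound list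
1 | tert-butyl 2-[(4R,6S)-6-formyl-2,2-dimethyl-1,3-dioxan-4-yl]acetate | O=C[C@@H]1C[C@H](CC(=O)OC(C)(C)C)OC(C)(C)O1 | starting material
2 | benzyltriphenylphosphonium bromide | [Br-].c1ccccc1C[P+](c1ccccc1)(c1ccccc1)c1ccccc1 | starting material
3 | benzylidenetriphenylphosphorane (ylide, not isolated) | c1ccccc1C=P(c1ccccc1)(c1ccccc1)c1ccccc1 | intermediate
4 | tert-butyl 2-[(4R,6S)-2,2-dimethyl-6-(2-phenylethenyl)-1,3-dioxan-4-yl]acetate (E/Z mixture) | c1ccccc1C=C[C@@H]1C[C@H](CC(=O)OC(C)(C)C)OC(C)(C)O1 | intermediate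
5 | tert-butyl 2-[(4R,6R)-2,2-dimethyl-6-(2-phenylethyl)-1,3-dioxan-4-yl]acetate | c1ccccc1CC[C@@H]1C[C@H](CC(=O)OC(C)(C)C)OC(C)(C)O1 | intermediate
6 | 2-[(4R,6R)-2,2-dimethyl-6-(2-phenylethyl)-1,3-dioxan-4-yl]acetaldehyde | c1ccccc1CC[C@@H]1C[C@H](CC=O)OC(C)(C)O1 | intermediate
7 | pent-1-en-4-yne | C=CCC#C | starting material
8 | chlorobis(cyclopentadienyl)[(1E)-penta-1,4-dien-1-yl]zirconium, Cp2Zr(Cl)(CH=CHCH2CH=CH2) (not isolated) | C=CC/C=C/[Zr](Cl)(C1C=CC=C1)C1C=CC=C1 | intermediate
9 | (3E)-hepta-3,6-dien-2-one | CC(=O)/C=C/CC=C | intermediate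
10 | lithium (3E)-hepta-1,3,6-trien-2-olate (not isolated) | [Li+].[O-]C(=C)/C=C/CC=C | intermediate
11 | trimethyl{[(3E)-hepta-1,3,6-trien-2-yl]oxy}silane | C=C(O[Si](C)(C)C)/C=C/CC=C | intermediate
12 | (4E,8S)-8-hydroxy-9-[(4S,6R)-2,2-dimethyl-6-(2-phenylethyl)-1,3-dioxan-4-yl]nona-1,4-dien-6-one | c1ccccc1CC[C@@H]1C[C@H](C[C@H](O)CC(=O)/C=C/CC=C)OC(C)(C)O1 | intermediate
13 | (2R,4R,5E)-1-[(4R,6R)-2,2-dimethyl-6-(2-phenylethyl)-1,3-dioxan-4-yl]-4-hydroxynona-5,8-dien-2-yl acetate | c1ccccc1CC[C@@H]1C[C@H](C[C@H](OC(C)=O)C[C@@H](O)/C=C/CC=C)OC(C)(C)O1 | intermediate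
14 | (2S,4R,5E)-2-(acetyloxy)-1-[(4R,6R)-2,2-dimethyl-6-(2-phenylethyl)-1,3-dioxan-4-yl]nona-5,8-dien-4-yl prop-2-enoate | c1ccccc1CC[C@@H]1C[C@H](C[C@H](OC(C)=O)C[C@@H](OC(=O)C=C)/C=C/CC=C)OC(C)(C)O1 | intermediate
15 | (4S,5E,8R)-8-(acetyloxy)-9-[(4R,6R)-2,2-dimethyl-6-(2-phenylethyl)-1,3-dioxan-4-yl]nona-1,5-dien-4-yl prop-2-enoate (not isolated) | c1ccccc1CC[C@@H]1C[C@H](C[C@H](OC(C)=O)C/C=C/[C@@H](OC(=O)C=C)CC=C)OC(C)(C)O1 | intermediate
16 | (2R,4E)-1-[(4R,6R)-2,2-dimethyl-6-(2-phenylethyl)-1,3-dioxan-4-yl]-5-[(2S)-6-oxo-3,6-dihydro-2H-pyran-2-yl]pent-4-en-2-yl acetate | c1ccccc1CC[C@@H]1C[C@H](C[C@H](OC(C)=O)C/C=C/[C@@H]2CC=CC(=O)O2)OC(C)(C)O1 | intermediate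
17 | (1E,4R,6R,8R)-6,8-dihydroxy-1-[(2S)-6-oxo-3,6-dihydro-2H-pyran-2-yl]-10-phenyldec-1-en-4-yl acetate | CC(=O)O[C@H](C/C=C/[C@@H]1CC=CC(=O)O1)C[C@H](O)C[C@H](O)CCc1ccccc1 | target

Total step count: 10. Longest linear sequence: 8 steps (1, 2, 3, 6, 7, 8, 9, 10); steps 4 and 5 prepare the side fragment 11.

Steps most likely to fail

Step 9. What may go wrong: mutual deactivation of the two catalysts, a slow acyloxy shift of the electron-poor acrylate, or hydride-mediated migration of the skipped C4 olefin into conjugation before the ring closes. In the fallback the C6 stereocentre is set by a reagent-controlled allylation and the side chain is joined by olefin cross-metathesis. It sets out from 6 and comes back at 16. Brown allylation of 6 with the Ipc2B(allyl) enantiomer made from (+)-Ipc2BOMe and allylmagnesium bromide (Re-face addition) should give the homoallylic alcohol F1, and Ac2O/pyridine gives the acetate F2. In parallel, allylation of acrolein with the enantiomeric reagent (from (−)-Ipc2BOMe, Si-face addition) gives (3S)-hexa-1,5-dien-3-ol F3, acryloyl chloride/iPr2NEt gives the acrylate F4, and ring-closing metathesis with first-generation Grubbs catalyst [RuCl2(PCy3)2(=CHPh)] gives (6S)-6-ethenyl-5,6-dihydro-2H-pyran-2-one F5. Cross-metathesis of F2 with F5 (second-generation Hoveyda–Grubbs catalyst, CH2Cl2, 40 °C) should then give 16 with the E olefin.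

Step 7. What may go wrong: single-electron reduction of the dienone by divalent samarium, retro-aldol cleavage, or migration of the acetate from O4' to O2' after the hydride transfer. The fallback separates acylation from reduction and uses reagent control; it sets out from 12 and comes back at 13. Acetylation of 12 (Ac2O, pyridine, 0 °C) gives the β-acetoxy dienone F6, and Corey–Bakshi–Shibata reduction with (S)-Me-CBS oxazaborolidine and catecholborane (toluene, −78 °C), the alkenyl group acting as the large substituent, should reduce the enone carbonyl to the (R)-C2' alcohol 13.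

Step 4. What may go wrong: sluggish copper-mediated acyl transfer, or migration of the skipped double bond into conjugation under the acylation conditions and during isolation of the volatile ketone. The fallback replaces acylation by carbonyl addition and a neutral oxidation; it sets out from 8 and comes back at 9. Transmetalation of 8 with Me2Zn (CH2Cl2, −65 °C) gives the alkenyl(methyl)zinc F7, addition to acetaldehyde gives racemic (3E)-hepta-3,6-dien-2-ol F8, and MnO2 (CH2Cl2, rt) oxidises the allylic alcohol to 9.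

Further compounds
F1 | step 9 | (2R)-1-[(4S,6R)-2,2-dimethyl-6-(2-phenylethyl)-1,3-dioxan-4-yl]pent-4-en-2-ol | c1ccccc1CC[C@@H]1C[C@H](C[C@H](O)CC=C)OC(C)(C)O1
F2 | step 9 | (2R)-1-[(4R,6R)-2,2-dimethyl-6-(2-phenylethyl)-1,3-dioxan-4-yl]pent-4-en-2-yl acetate | c1ccccc1CC[C@@H]1C[C@H](C[C@H](OC(C)=O)CC=C)OC(C)(C)O1
F3 | step 9 | (3S)-hexa-1,5-dien-3-ol | C=C[C@@H](O)CC=C
F4 | step 9 | (3S)-hexa-1,5-dien-3-yl prop-2-enoate | C=C[C@@H](OC(=O)C=C)CC=C
F5 | step 9 | (6S)-6-ethenyl-5,6-dihydro-2H-pyran-2-one | C=C[C@@H]1CC=CC(=O)O1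
F6 | step 7 | (2S,5E)-1-[(4R,6R)-2,2-dimethyl-6-(2-phenylethyl)-1,3-dioxan-4-yl]-4-oxonona-5,8-dien-2-yl acetate | c1ccccc1CC[C@@H]1C[C@H](C[C@H](OC(C)=O)CC(=O)/C=C/CC=C)OC(C)(C)O1
F7 | step 4 | methyl[(1E)-penta-1,4-dien-1-yl]zinc | C[Zn]/C=C/CC=C
F8 | step 4 | (3E)-hepta-3,6-dien-2-ol (racemic) | CC(O)/C=C/CC=C
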